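The cyclopentane ring (C1, C2, C3, C9, C10) is disconnected at C1–C2 and C9–C10. Because this ring is fused at C3–C9 directly beside the C8 oxygen of the seven-membered ring, a C8 ketone with a cyclopropane spanning C9, C3 and C2 is a masked C2 radical/C9 enolate pair. One samarium-catalysed radical relay with 3-methylbut-1-yne forms both bonds and closes the cyclopentene that carries the isopropyl group on C10. The precursor is an enantiopure 6-silyloxy-7-methylbicyclo[5.1.0]octan-2-one, made from a lipase-desymmetrised cycloheptenediol; dihydroxylation, C6-methyl enone construction, Luche reduction and esterifications follow.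

Key step: step 8

Locants: the cyclopentane is C1 (acetoxy), C2, C3 (methyl, ring fusion), C9 (H, ring fusion), C10 (hydroxyl, isopropyl); the cycloheptene runs from C3 through C4 (hydroxyl), C5, C6 (methyl), C7 and C8 (aroyloxy) to C9.

Design of the precursor: the C4 oxygen is a TBS ether trans to the cyclopropane methylene. It steers the cyclopropanation, is inert to samarium, and leaves only in the last step together with the phenol silyl ether. C5–C7 stay unfunctionalised, so the ketyl is a plain alkyl ketyl with no competing radical acceptor in the ring.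

Assumption: the lipase in step 2 acylates the (R)-configured carbinol of the meso diol, the usual preference of lipases for secondary alcohols.

Step 1
Reactants: 1 cyclohepta-1,3-diene
Product: 3 cis-cyclohept-2-ene-1,4-diol (meso), via endoperoxide 2 (not isolated)
Conditions: O2, tetraphenylporphyrin (cat.), hν (visible), CH2Cl2, 0 °C; then thiourea, MeOH, rt
Reagents that add atoms: dioxygen, O=O
Why: Singlet-oxygen (4+2) cycloaddition across the cyclic 1,3-diene puts both oxygens on one face, and thiourea reduction of the O–O bond leaves the cis (meso) ene-diol.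

Step 2
Reactants: 3 cis-cyclohept-2-ene-1,4-diol
Product: 4 (1R,4S)-4-hydroxycyclohept-2-en-1-yl acetate
Conditions: immobilised Candida antarctica lipase B, isopropenyl acetate, tBuOMe, rt
Reagents that add atoms: isopropenyl acetate, CC(=C)OC(C)=O
Why: Lipase-catalysed desymmetrising transesterification of a meso diol should acylate the (R)-carbinol, so the free (S)-carbinol, the future C4, carries the absolute configuration of the whole route.

Step 3
Reactants: 4 (1R,4S)-4-hydroxycyclohept-2-en-1-yl acetate
Product: 5 (1R,4S)-4-(tert-butyldimethylsilyloxy)cyclohept-2-en-1-yl acetate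
Conditions: TBSCl, imidazole, DMF, rt
Reagents that add atoms: tert-butyldimethylsilyl chloride, CC(C)(C)[Si](C)(C)Cl
Why: Standard silylation of the free secondary allylic alcohol, with no stereocentre touched.

Step 4
Reactants: 5 (1R,4S)-4-(tert-butyldimethylsilyloxy)cyclohept-2-en-1-yl acetate
Product: 6 (1R,4S)-4-(tert-butyldimethylsilyloxy)cyclohept-2-en-1-ol
Conditions: K2CO3 (cat.), MeOH, 0 °C → rt
Reagents that add atoms: none
Why: Base-catalysed transesterification (methanolysis) removes the acetate while the silyl ether stays.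

Step 5
Reactants: 6 (1R,4S)-4-(tert-butyldimethylsilyloxy)cyclohept-2-en-1-ol
Product: 7 (S)-4-(tert-butyldimethylsilyloxy)cyclohept-2-en-1-one
Conditions: Dess–Martin periodinane, CH2Cl2, rt
Reagents that add atoms: none
Why: Dess–Martin oxidation of the allylic alcohol should give the enone without touching C4.

Step 6
Reactants: 7 (S)-4-(tert-butyldimethylsilyloxy)cyclohept-2-en-1-one
Product: 9 (S)-4-(tert-butyldimethylsilyloxy)-3-methylcyclohept-2-en-1-one, via lithium enolate 8 (not isolated)
Conditions: Me2CuLi (from MeLi, CuI), Et2O, −78 °C; then PhS(Cl)=NtBu, THF, −78 °C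
Reagents that add atoms: lithium dimethylcuprate, [Li+].C[Cu-]C
Why: Gilman cuprate 1,4-addition (anti to the C4 silyl ether) is followed by Mukaiyama dehydrogenation of the enolate with the sulfinimidoyl chloride, whose syn-elimination can only take C3–H and so restores the C9=C3 double bond with the methyl in place, erasing the transient C3 centre.

Step 7
Reactants: 9 (S)-4-(tert-butyldimethylsilyloxy)-3-methylcyclohept-2-en-1-one, 10 trimethylsulfoxonium iodide
Product: 11 (1R,6S,7S)-6-(tert-butyldimethylsilyloxy)-7-methylbicyclo[5.1.0]octan-2-one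
Conditions: NaH, DMSO, rt → 50 °C
Reagents that add atoms: none
Why: Corey–Chaykovsky cyclopropanation, in which the sulfoxonium ylide should add to C3 anti to the neighbouring silyl ether and the enolate closes the three-membered ring on the same face, setting C3 and C9 with the methylene (C2) trans to the C4 oxygen.

Step 8
Reactants: 11 (1R,6S,7S)-6-(tert-butyldimethylsilyloxy)-7-methylbicyclo[5.1.0]octan-2-one, 12 3-methylbut-1-yne
Product: 13 (3aR,8S,8aS)-8-(tert-butyldimethylsilyloxy)-8a-methyl-3-(propan-2-yl)-3a,5,6,7,8,8a-hexahydroazulen-4(1H)-one (cis-fused C8 ketone with C1=C10 alkene)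
Conditions: SmI2 (25 mol%), Sm metal (25 mol%), 12 (10 equiv), THF, 60 °C, sealed tube
Reagents that add atoms: none
Why: Proposed new method: SmI2 transfers an electron to the C8 ketone of 11, the ketyl opens the external C9–C2 cyclopropane bond (the bond best aligned with the ketyl π-system, as in dissolving-metal openings of bicyclo[n.1.0]alkan-2-ones) to a primary C2 radical and a trivalent samarium enolate, the radical adds to the unsubstituted carbon of 12 (C1), the σ-vinyl radical at C10 attacks the enolate carbon C9, and the new ketyl returns its electron to trivalent samarium so that SmI2 turns over. The closest known reaction type is the SmI2-catalysed radical-relay (3+2) coupling of aryl and simple alkyl cyclopropyl ketones with alkynes, where samarium metal keeps the catalyst alive for hard-to-reduce alkyl ketones; new here are the fused ketone with a quaternary cyclopropane carbon, the neopentyl-type radical and the unactivated alkyne, hence the large excess of 12. The cyclopentene closes by 5-exo-trig attack of the vinyl radical on C9. C9 is planar in the enolate and is re-formed in this closure: the three-atom tether hangs from C3 and can reach the adjacent C9 only on its own face, so the ring fusion must be cis (C3–CH3 and C9–H on one side), while C3 and C4 are untouched. The step needs external instead of ring-fusion bond cleavage (stereoelectronic overlap in a reversible opening), attack at the alkyne terminus (sterics and the more substituted vinyl radical) and ring closure faster than 1,5-hydrogen transfer from C4–H (a five-membered closure onto an electron-rich enolate held next to the radical). The neutral medium should leave the C1=C10 double bond out of conjugation with the ketone.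

Step 9
Reactants: 13 cis-fused C8 ketone with C1=C10 alkene
Product: 14 C1,C10-cis-diol of the C8 ketone (both hydroxyls on the face of C3–CH3 and C9–H; C4 silyl ether unchanged)
Conditions: OsO4 (5 mol%), NMO, acetone/H2O, rt
Reagents that add atoms: N-methylmorpholine N-oxide, C[N+]1([O-])CCOCC1; water, O
Why: Upjohn syn-dihydroxylation, in which OsO4 should attack the trisubstituted C1=C10 alkene from the convex face of the cis-fused bicycle (the face of C3–CH3 and C9–H), setting C1 and C10 together while the neutral medium keeps the β,γ-double bond from migrating beforehand.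

Step 10
Reactants: 14 C1,C10-cis-diol of the C8 ketone
Product: 15 C1,C10-O-isopropylidene acetal (acetonide) of 14
Conditions: 2-methoxypropene, PPTS (cat.), CH2Cl2, 0 °C → rt
Reagents that add atoms: 2-methoxypropene, COC(C)=C
Why: Acid-catalysed acetonide formation on the cis-1,2-diol blocks retro-aldol cleavage and β-elimination of the C10 oxygen during the enolate steps that follow.

Step 11
Reactants: 15 acetonide-protected C8 ketone
Product: 17 acetonide-protected C6=C7 enone (C8 ketone), via lithium enolate 16 (not isolated)
Conditions: LDA, THF, −78 °C; then PhS(Cl)=NtBu, −78 °C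
Reagents that add atoms: none
Why: Kinetic deprotonation by LDA should occur at the unhindered C7 methylene (C9–H is tertiary and flanked by two fully substituted carbons), and Mukaiyama dehydrogenation of that enolate gives the C6=C7 enone.

Step 12
Reactants: 17 acetonide-protected C6=C7 enone
Product: 19 acetonide-protected C6-methyl C6=C7 enone (C8 ketone), via lithium enolate 18 (not isolated)
Conditions: Me2CuLi (from MeLi, CuI), Et2O/THF, −78 °C; then PhS(Cl)=NtBu, −78 °C
Reagents that add atoms: lithium dimethylcuprate, [Li+].C[Cu-]C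
Why: Cuprate 1,4-addition brings in the C6 methyl and the resulting enolate is dehydrogenated in the same flask (Mukaiyama dehydrogenation), the syn-elimination using C6–H to give the trisubstituted enone and erasing the C6 centre formed on the way.

Step 13
Reactants: 19 acetonide-protected C6-methyl C6=C7 enone
Product: 20 acetonide-protected (8S)-allylic alcohol (C8–OH trans to C9–H, on the side of C10)
Conditions: NaBH4, CeCl3·7H2O, MeOH, −78 → −20 °C
Reagents that add atoms: none
Why: Luche 1,2-reduction, in which hydride should arrive from the convex face of the cycloheptenone (the side of C9–H and C3–CH3, away from the C10 isopropyl group on the folded cyclopentane), placing the C8 hydroxyl trans to C9–H as in the target.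

Step 14
Reactants: 21 4-hydroxybenzoic acid
Product: 23 4-(tert-butyldimethylsilyloxy)benzoic acid, via silyl ester 22 (not isolated)
Conditions: TBSCl (2.5 equiv), imidazole, DMF, rt; then AcOH/THF/H2O, rt
Reagents that add atoms: tert-butyldimethylsilyl chloride, CC(C)(C)[Si](C)(C)Cl
Why: Exhaustive silylation followed by mild hydrolysis of the labile silyl ester leaves the acid-stable aryl silyl ether (standard phenol protection).

Step 15
Reactants: 20 acetonide-protected (8S)-allylic alcohol, 23 4-(tert-butyldimethylsilyloxy)benzoic acid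
Product: 24 C8 4-(tert-butyldimethylsilyloxy)benzoate of 20
Conditions: DCC, DMAP (cat.), CH2Cl2, rt
Reagents that add atoms: none
Why: Steglich esterification of the only free hydroxyl, the C8 allylic alcohol, proceeds with retention at C8.

Step 16
Reactants: 24 C8 4-(tert-butyldimethylsilyloxy)benzoate with C1,C10 acetonide
Product: 25 C1,C10-diol C8 4-(tert-butyldimethylsilyloxy)benzoate (C4 silyl ether retained)
Conditions: CSA (cat.), MeOH, 0 °C → rt
Reagents that add atoms: none
Why: Acid-catalysed transketalisation to methanol frees the C1/C10 diol, while the hindered secondary and the aryl silyl ethers should survive catalytic acid at low temperature.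

Step 17
Reactants: 25 C1,C10-diol C8 4-(tert-butyldimethylsilyloxy)benzoate
Product: 26 C1 acetate of 25 (C10 hydroxyl free)
Conditions: Ac2O, pyridine, DMAP (cat.), CH2Cl2, 0 °C → rt
Reagents that add atoms: acetic anhydride, CC(=O)OC(C)=O
Why: DMAP-catalysed acetylation should reach only the secondary C1 hydroxyl, the tertiary C10 hydroxyl being too hindered to react.

Step 18
Reactants: 26 bis-silylated C1 acetate
Product: 27 (1R,2S,3aS,4S,8S,8aR)-2-acetoxy-1,4-dihydroxy-3a,6-dimethyl-1-(propan-2-yl)-1,2,3,3a,4,5,8,8a-octahydroazulen-8-yl 4-hydroxybenzoate (CNP0146780.2)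
Conditions: HF·pyridine, pyridine, THF, 0 °C → rt
Reagents that add atoms: none
Why: Fluoride-mediated desilylation with buffered HF·pyridine removes the aryl and the C4 silyl ethers and should leave the two esters, the tertiary alcohol and the allylic system untouched.

Compound list
1 | cyclohepta-1,3-diene | C1=CC=CCCC1 | starting material
2 | 6,7-dioxabicyclo[3.2.2]non-8-ene (meso endoperoxide) | C1=C[C@H]2CCC[C@@H]1OO2 | intermediate
3 | cis-cyclohept-2-ene-1,4-diol (meso, 1R,4S) | C1=C[C@H](O)CCC[C@@H]1O | intermediate
4 | (1R,4S)-4-hydroxycyclohept-2-en-1-yl acetate | C1=C[C@H](OC(C)=O)CCC[C@@H]1O | intermediate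
5 | (1R,4S)-4-(tert-butyldimethylsilyloxy)cyclohept-2-en-1-yl acetate | C1=C[C@H](OC(C)=O)CCC[C@@H]1O[Si](C)(C)C(C)(C)C | intermediate
6 | (1R,4S)-4-(tert-butyldimethylsilyloxy)cyclohept-2-en-1-ol | C1=C[C@H](O)CCC[C@@H]1O[Si](C)(C)C(C)(C)C | intermediate
7 | (S)-4-(tert-butyldimethylsilyloxy)cyclohept-2-en-1-one | C1=CC(=O)CCC[C@@H]1O[Si](C)(C)C(C)(C)C | intermediate
8 | lithium (3S,4S)-4-(tert-butyldimethylsilyloxy)-3-methylcyclohept-1-en-1-olate (methyl trans to the silyl ether) | [Li+].[O-]C1=C[C@H](C)[C@@H](O[Si](C)(C)C(C)(C)C)CCC1 | intermediate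
9 | (S)-4-(tert-butyldimethylsilyloxy)-3-methylcyclohept-2-en-1-one | CC1=CC(=O)CCC[C@@H]1O[Si](C)(C)C(C)(C)C | intermediate
10 | trimethylsulfoxonium iodide | C[S+](C)(C)=O.[I-] | starting material
11 | (1R,6S,7S)-6-(tert-butyldimethylsilyloxy)-7-methylbicyclo[5.1.0]octan-2-one (C8 ketone, C9–C3–C2 cyclopropane, methylene trans to the C4 silyl ether) | C1[C@]2(C)[C@@H](O[Si](C)(C)C(C)(C)C)CCCC(=O)[C@H]12 | intermediate
12 | 3-methylbut-1-yne | CC(C)C#C | starting material
13 | (3aR,8S,8aS)-8-(tert-butyldimethylsilyloxy)-8a-methyl-3-(propan-2-yl)-3a,5,6,7,8,8a-hexahydroazulen-4(1H)-one (cis-fused; C8 ketone, C1=C10 alkene, C10 isopropyl) | C1(C(C)C)=CC[C@]2(C)[C@@H](O[Si](C)(C)C(C)(C)C)CCCC(=O)[C@H]12 | intermediate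
14 | cis-fused C8 ketone with C1,C10-cis-diol (hydroxyls, C3–CH3 and C9–H on one face), C10 isopropyl, C4 silyl ether | O[C@H]1C[C@]2(C)[C@@H](O[Si](C)(C)C(C)(C)C)CCCC(=O)[C@@H]2[C@]1(O)C(C)C | intermediate
15 | C1,C10-O-isopropylidene acetal of 14 | CC1(C)O[C@H]2C[C@]3(C)[C@@H](O[Si](C)(C)C(C)(C)C)CCCC(=O)[C@@H]3[C@]2(O1)C(C)C | intermediate
16 | lithium C7=C8 enolate of 15 | [Li+].CC1(C)O[C@H]2C[C@]3(C)[C@@H](O[Si](C)(C)C(C)(C)C)CCC=C([O-])[C@@H]3[C@]2(O1)C(C)C | intermediate
17 | acetonide-protected C6=C7 enone (C8 ketone) | CC1(C)O[C@H]2C[C@]3(C)[C@@H](O[Si](C)(C)C(C)(C)C)CC=CC(=O)[C@@H]3[C@]2(O1)C(C)C | intermediate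
18 | lithium C7=C8 enolate carrying the new C6 methyl (C6 configuration not controlled, erased in the same flask) | [Li+].CC1(C)O[C@H]2C[C@]3(C)[C@@H](O[Si](C)(C)C(C)(C)C)CC(C)C=C([O-])[C@@H]3[C@]2(O1)C(C)C | intermediate
19 | acetonide-protected C6-methyl C6=C7 enone (C8 ketone) | CC1(C)O[C@H]2C[C@]3(C)[C@@H](O[Si](C)(C)C(C)(C)C)CC(C)=CC(=O)[C@@H]3[C@]2(O1)C(C)C | intermediate
20 | acetonide-protected (8S)-allylic alcohol (C8–OH trans to C9–H) | CC1(C)O[C@H]2C[C@]3(C)[C@@H](O[Si](C)(C)C(C)(C)C)CC(C)=C[C@H](O)[C@@H]3[C@]2(O1)C(C)C | intermediate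
21 | 4-hydroxybenzoic acid | OC(=O)c1ccc(O)cc1 | starting material
22 | tert-butyldimethylsilyl 4-(tert-butyldimethylsilyloxy)benzoate | CC(C)(C)[Si](C)(C)OC(=O)c1ccc(O[Si](C)(C)C(C)(C)C)cc1 | intermediate
23 | 4-(tert-butyldimethylsilyloxy)benzoic acid | CC(C)(C)[Si](C)(C)Oc1ccc(cc1)C(O)=O | intermediate
24 | C8 4-(tert-butyldimethylsilyloxy)benzoate of 20 | CC1(C)O[C@H]2C[C@]3(C)[C@@H](O[Si](C)(C)C(C)(C)C)CC(C)=C[C@H](OC(=O)c4ccc(O[Si](C)(C)C(C)(C)C)cc4)[C@@H]3[C@]2(O1)C(C)C | intermediate
25 | C1,C10-diol C8 4-(tert-butyldimethylsilyloxy)benzoate, C4 silyl ether | O[C@H]1C[C@]2(C)[C@@H](O[Si](C)(C)C(C)(C)C)CC(C)=C[C@H](OC(=O)c3ccc(O[Si](C)(C)C(C)(C)C)cc3)[C@@H]2[C@]1(O)C(C)C | intermediate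
26 | C1 acetate of 25 | CC(=O)O[C@H]1C[C@]2(C)[C@@H](O[Si](C)(C)C(C)(C)C)CC(C)=C[C@H](OC(=O)c3ccc(O[Si](C)(C)C(C)(C)C)cc3)[C@@H]2[C@]1(O)C(C)C | intermediate
27 | (1R,2S,3aS,4S,8S,8aR)-2-acetoxy-1,4-dihydroxy-3a,6-dimethyl-1-(propan-2-yl)-1,2,3,3a,4,5,8,8a-octahydroazulen-8-yl 4-hydroxybenzoate | CC(=O)O[C@H]1C[C@]2(C)[C@@H](O)CC(C)=C[C@H](OC(=O)c3ccc(O)cc3)[C@@H]2[C@]1(O)C(C)C | target

Total step count: 18. Longest linear sequence: 17 steps (steps 1–13 and 15–18; step 14 is a one-step side branch).

Steps most likely to fail

1. Step 8 (Proposed new method). The radical relay may stall: electron transfer to the alkyl ketone or capture of the hindered primary radical by the unactivated alkyne may be too slow. The reversible ring opening would then drain into over-reduction, cleavage of the ring-fusion bond, or 1,5-hydrogen transfer from C4–H to the vinyl radical. The fallback sets out from enone 9 (bypassing 11) and comes back at 13, using a Lewis-acid (trimethylsilyl)allene cyclopentene annulation (Danheiser annulation) that makes the same two bonds by polar chemistry. Commercial 3-(trimethylsilyl)prop-2-yn-1-ol is mesylated (MsCl, Et3N, CH2Cl2) to 3-(trimethylsilyl)prop-2-yn-1-yl methanesulfonate F1, which with iPrMgCl and CuBr·LiBr (THF, −78 °C, anti-SN2′) should give trimethyl(4-methylpenta-1,2-dien-3-yl)silane F2. With TiCl4 (CH2Cl2, −78 °C) the allene terminus of F2 adds to C3 of 9 anti to the silyl ether, the β-silyl vinyl cation undergoes a 1,2-silyl shift and the titanium enolate closes C9–C10, giving the C1-trimethylsilyl analogue of 13 F3. Ipso-protodesilylation of the vinylsilane (TFA, CH2Cl2, 0 °C, short contact) would return 13.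

2. Step 7. Conjugate addition of the ylide to the hindered β,β-disubstituted enone may be slow, letting carbonyl attack or enolisation compete and eroding facial selectivity on warming. The fallback sets out from 9 and comes back at 11, replacing ylide addition by hydroxyl-directed cyclopropanation. Reagent-controlled Corey–Bakshi–Shibata reduction of 9 ((R)-2-methyl-CBS-oxazaborolidine, BH3·SMe2, THF) should give the trans allylic alcohol (1S,4S)-4-(tert-butyldimethylsilyloxy)-3-methylcyclohept-2-en-1-ol F4. Simmons–Smith–Furukawa cyclopropanation (Et2Zn, CH2I2, CH2Cl2, 0 °C) delivers the methylene syn to the zinc alkoxide and hence anti to the silyl ether, giving (1R,2S,6S,7S)-6-(tert-butyldimethylsilyloxy)-7-methylbicyclo[5.1.0]octan-2-ol F5. Dess–Martin oxidation returns 11.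

3. Step 13. Hydride delivery to the flexible cycloheptenone may show poor facial selectivity, giving mainly or partly the C8 epimer. The fallback sets out from 19 and comes back at 24: the C8-epimeric allylic alcohol (acetonide-protected 8-epi-20) F6 is carried forward instead of being discarded. Mitsunobu esterification of F6 with acid 23 (PPh3, DIAD, THF, 0 °C) installs the aroyl ester with inversion at C8 and so gives 24 directly.

Further compounds
F1 | step 8 | 3-(trimethylsilyl)prop-2-yn-1-yl methanesulfonate | C[Si](C)(C)C#CCOS(C)(=O)=O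
F2 | step 8 | trimethyl(4-methylpenta-1,2-dien-3-yl)silane | C=C=C(C(C)C)[Si](C)(C)C
F3 | step 8 | C1-trimethylsilyl analogue of 13 (vinylsilane) | C1(C(C)C)=C([Si](C)(C)C)C[C@]2(C)[C@@H](O[Si](C)(C)C(C)(C)C)CCCC(=O)[C@H]12
F4 | step 7 | (1S,4S)-4-(tert-butyldimethylsilyloxy)-3-methylcyclohept-2-en-1-ol | CC1=C[C@@H](O)CCC[C@@H]1O[Si](C)(C)C(C)(C)C
F5 | step 7 | (1R,2S,6S,7S)-6-(tert-butyldimethylsilyloxy)-7-methylbicyclo[5.1.0]octan-2-ol | C1[C@]2(C)[C@@H](O[Si](C)(C)C(C)(C)C)CCC[C@H](O)[C@H]12
F6 | step 13 | acetonide-protected (8R)-allylic alcohol (C8 epimer of 20) | CC1(C)O[C@H]2C[C@]3(C)[C@@H](O[Si](C)(C)C(C)(C)C)CC(C)=C[C@@H](O)[C@@H]3[C@]2(O1)C(C)C
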